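## Structural features

The target 22 is a 3→8''-linked biflavonoid. A flavanone (phloroglucinol ring A fused to the dihydropyranone ring C, with a 4-hydroxyphenyl ring B on C2) is bonded through C3 to C8'' of an apigenin-type flavone, and the flavone 7''-hydroxyl carries a hydrogen sulfate. The only stereocentres, C2 (R) and C3 (S), are neighbours in ring C and trans; C3 lies α to the C4 ketone and can equilibrate, so only C2 must be fixed in the absolute sense. Fragile features are the aryl sulfate monoester (solvolysed by acid, so it has to come late), the flavanone (base opens ring C by retro-oxa-Michael reaction and would racemise C2), the flavone enone (over-reduction) and six phenols, of which exactly one is sulfated. The real difficulty is the C3–C8'' bond, an sp3–sp2 bond to a flavone carbon flanked by O7'' and the pyranone oxygen and placed between the 2-aryl group and the ketone; rotation about it is slow but is not a stereoelement to be controlled. The key step uses two facts about ring C. The unit O1–C2 is an O-aryl oxocarbenium ion conjugated through C8a–C4a with the symmetric ring A, whose two ortho carbons are equivalent. C3–C4 correspond to an alkyne polarised by nitrogen, in which C3 is the nucleophilic carbon already bonded to C8'' and C4 arrives at the ketone oxidation level as an enamide carbon.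

## Logic of the disconnections

22 to 20 (through 21): the five benzyl–oxygen bonds are cut last. The sulfate tolerates neither acid nor forcing base, so the final deprotection must be neutral. This demands a hydrogenolysis that spares the S–O bond, the flavone C2''=C3'' bond and the C4 carbonyl, and a cold, stoichiometric protonation of the salt.

20 to 18: the O–S bond is cut. In 18 the flavone 7''-hydroxyl is the only free phenol, so the site of sulfation is decided by the protecting-group pattern and not by reagent selectivity. The demand is a 7''-oxygen that was marked differently from the other five from the start.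

18 to 17 to 16: first the Si–O bond, then the C4=O group is traced back to the C4–N bond of an enamide. C3 therefore need not be carried as a stereocentre; it is created on hydrolysis and settles trans to the 2-aryl group. The demand is a hydrolysis mild enough not to ionise the doubly benzylic C2–O1 bond.

16 to 5 and 13 (key disconnection): C2–C3 and C4–C4a are cut. Two fragments of similar size are joined, ring C is closed and C2 is set in one operation, and the hindered C3–C8'' bond is already present in 13. The demands are ionisation of 5 by loss of methanol, attack of the ynamide through its flavone-bearing carbon, ring closure faster than any capture of the keteniminium ion, and facial control by a chiral counter-anion.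

5 to 2 and 3 (through 4), and 2 to 1: the aryl–O–C acetal bond is cut. It is formed under basic conditions, because an acid-catalysed exchange would let the electron-rich ring of 3 react at carbon. The gain is a two-step access to the oxocarbenium precursor; the demand is handling of an acid-labile mixed acetal.

13 to 11 and 12: the C8''–C(sp) bond is cut. The whole ynamide is delivered in one Sonogashira coupling instead of an alkyne installation followed by bromination and C–N coupling. The demand is a coupling at a di-ortho-substituted iodide.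

11 to 10 to 9 to 8 to 7 to 6: the Si–O bond, the relay acetal, the C8''–I bond, two benzyl–oxygen bonds and the first acetal bond are cut in turn. The order is dictated by phenol acidity (7 > 4' > 5) and by the rule that iodination goes to C8 once O5 is alkylated. A silyl ether would not survive the benzylation, hence the methoxymethyl relay. The two extra steps buy a bulky silyl ether whose oxygen is a poor nucleophile next to the future keteniminium carbon, where an acetal oxygen would invite benzofuran formation.

## Other disconnections considered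

Alternative 1: The cut runs through O1–C2 and C3–C4, so that ring C is assembled from the salicylaldehyde A1 (C4, C4a, C8a, O1) and the E-stilbene A2 (C2, C3). In the forward sense A1 would be converted by an orthoformate and a chiral N-triflylphosphoramide into a 4-methoxy ortho-quinone methide, which should add across the alkene of A2 in an inverse-demand hetero-Diels–Alder reaction to give the 2,3-trans-3,4-trans 4-methoxyflavan A3.
- In favour: the reaction class is established for styrenes; C2 and C3 are fixed in the same event, trans from the E geometry, so C3 does not depend on a later equilibration; the regiochemistry is sound because the 4-benzyloxyphenyl group stabilises charge at C2; A2 is one Heck reaction away from an 8-iodoflavone such as 9.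
- Against: the dienophile is a 1,2-diaryl alkene whose flavonyl end is di-ortho-substituted, twisted and electron-poor, and the quinone methide from A1 is stabilised by three oxygen donors and correspondingly sluggish. C4 arrives as a methyl ether at the alcohol oxidation level, so ether cleavage and an oxidation are needed before the sequence can join at 18. The methoxymethyl ether of A2 sits in a strongly acidic medium.
- Comparison: Alternative 1 is the better on precedent and on direct control of both stereocentres, and about equal in the length of the way to its precursors. The chosen plan is the better on oxidation level (the enamide is the ketone in disguise) and presents the hindered flavone carbon on a linear sp carbon and not on a twisted alkene. Alternative 1 should need one or two steps more.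

Alternative 2: Only C3–C4 is cut, in the umpolung sense: C4 becomes the acyl anion equivalent of an aldehyde and C3 the exocyclic carbon of an ortho-quinone methide spanning C7'' and C8'' of the flavone. The precursor A4 is a ring A salicylaldehyde whose phenol oxygen is bonded to C2, with an acetate on C3 and a silyl group on O7''. Fluoride (CsF) would remove the silyl group, acetate would leave, and the Breslow intermediate formed from the aldehyde and a chiral triazolium-derived carbene would add to C3 (intramolecular Stetter-type closure) to give A5, which is identical with 18.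
- In favour: C4 is delivered as the ketone and the flavone 7''-hydroxyl emerges free and alone, so only sulfation and hydrogenolysis remain, two steps fewer after the key step than in the chosen plan. Carbene-catalysed chromanone closures and acyl-anion additions to quinone methides are both known.
- Against: C2 is not made in the key step. It must be built enantiopure into A4 as a benzylic aryl ether next to the acetoxy carbon, which calls for a stilbene, an asymmetric dihydroxylation, differentiation of two benzylic hydroxyls and O-arylation of a hindered secondary alcohol. The quinone methide has a C2–H and a β-aryloxy group and can decay by hydrogen shift or elimination. Since C3 is epimerisable, the chiral carbene adds little.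
- Comparison: Alternative 2 is the better in the endgame and in resting on reactions of known type, and its C2 control would come from a dependable reaction. The chosen plan is the better in convergence and total length (A4 alone should take more steps than 5 and 13 together) and in making C2 in the ring-forming step.

Alternative 3: The cut is C2–C3. The precursor A6 is an α-aryl-α-diazo ketone in which C3 carries the diazo group between the ring A carbonyl and C8'', and ring A carries three identical 4-(benzyloxy)benzyl ethers. The carbene generated with Rh2(S-PTTL)4 would insert into a benzylic C–H bond of one of the two equivalent ortho ethers (1,6-insertion) and close ring C as A7.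
- In favour: C2–C3 and both stereocentres are made at the ketone oxidation level; the symmetry of ring A is used as in the chosen plan; insertion next to an ether oxygen under chiral dirhodium carboxylates is a known reaction type; the extra benzyl-type ethers fall in the final hydrogenolysis, so the endgame after A7 is one step shorter than after 16.
- Against: ortho-alkoxy diazo ketones readily form five-membered oxonium ylides that rearrange by 1,2-shift to benzofuranones, in competition with the six-membered insertion. The carbene carbon is hemmed in by a 2,4,6-trisubstituted aroyl group and a di-ortho-substituted flavonyl group. A6 requires a deoxybenzoin whose C3–C8'' bond must be made by enolate arylation at the hindered flavone carbon, followed by diazo transfer.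
- Comparison: Alternative 3 is the equal in its use of symmetry and the better in oxidation-level economy and in the maturity of its reaction class. The chosen plan is the better in chemoselectivity of the ring-forming event (no ylide channel) and in how the C3–C8'' bond is made. The step counts should be about the same.

Key step: step 9

Assumption: 12 is bought (it is marketed as an amide-coupling reagent); the hydrogen sulfate 22 is taken as the target form and its sodium salt 21 as the storage form.

Remark: C2 is S in 16 and R from 17 onwards with the same arrangement in space, because C3 outranks the 2-aryl group only while it is an sp2 carbon bonded to the nitrogen-bearing C4.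

## Route

Step 1
Reactants: 1 4-(benzyloxy)benzaldehyde
Product: 2 1-(benzyloxy)-4-(dimethoxymethyl)benzene
Conditions: HC(OMe)3, MeOH, TsOH·H2O (cat.), rt; then Et3N
Reagents that add atoms: trimethyl orthoformate, COC(OC)OC; methanol, CO
Why: Acid-catalysed acetalisation, driven by the orthoformate as water scavenger; the benzyl ether is inert.

Step 2
Reactants: 2 1-(benzyloxy)-4-(dimethoxymethyl)benzene; 3 3,5-bis(benzyloxy)phenol
Product: 5 1,3-bis(benzyloxy)-5-{[4-(benzyloxy)phenyl](methoxy)methoxy}benzene (racemic), via α-chloro ether 4 (not isolated)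
Conditions: AcCl (1.05 equiv), ZnBr2 (0.1 mol %), toluene, 0 °C to rt; then sodium salt of 3 (NaH, THF), −20 °C to rt; Et3N-deactivated silica
Reagents that add atoms: none
Why: Acetal–acyl chloride exchange gives the α-chloro ether 4 (the reaction by which chloromethyl ethers are made), and the sodium phenoxide of 3 displaces chloride at oxygen in a Williamson-type acetal formation, as in the methoxymethylation of phenols. Basic conditions avoid the Friedel–Crafts C-alkylation of the phloroglucinol ring that an acid-catalysed exchange with 3 would invite; the acetal carbon is racemic, which is immaterial because it becomes planar in step 9.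

Step 3
Reactants: 6 apigenin
Product: 7 5-hydroxy-2-(4-hydroxyphenyl)-7-(methoxymethoxy)-4H-chromen-4-one
Conditions: MOMCl (1.05 equiv), iPr2NEt (1.2 equiv), DMF, 0 °C
Reagents that add atoms: chloromethyl methyl ether, COCCl
Why: The 7-hydroxyl is the most acidic phenol (vinylogous acid through C4=O) and the 5-hydroxyl is hydrogen-bonded, so one equivalent of a weak base should give regioselective O-alkylation at O7 (Williamson-type etherification).

Step 4
Reactants: 7 5-hydroxy-2-(4-hydroxyphenyl)-7-(methoxymethoxy)-4H-chromen-4-one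
Product: 8 5-(benzyloxy)-2-[4-(benzyloxy)phenyl]-7-(methoxymethoxy)-4H-chromen-4-one
Conditions: BnBr (2.6 equiv), K2CO3 (4 equiv), KI (cat.), DMF, 70 °C
Reagents that add atoms: benzyl bromide, BrCc1ccccc1
Why: Williamson benzylation of the 4'- and 5-hydroxyls; heat is needed for the chelated 5-hydroxyl, and the methoxymethyl ether is stable to base, which a silyl ether at O7 would not be.

Step 5
Reactants: 8 5-(benzyloxy)-2-[4-(benzyloxy)phenyl]-7-(methoxymethoxy)-4H-chromen-4-one
Product: 9 5-(benzyloxy)-2-[4-(benzyloxy)phenyl]-8-iodo-7-(methoxymethoxy)-4H-chromen-4-one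
Conditions: I2 (1.1 equiv), CF3CO2Ag (1.1 equiv), NaHCO3 (2 equiv), CH2Cl2, 0 °C to rt, dark
Reagents that add atoms: iodine, II
Why: Electrophilic aromatic iodination by trifluoroacetyl hypoiodite formed in the flask; in 5,7-dialkoxyflavones the attack should go to C8 (ortho to O7 and the ring oxygen, para to O5), C6 being flanked by two alkoxy groups and ring B being deactivated by the enone. NaHCO3 takes up the acid so that the acetal at O7 survives.

Step 6
Reactants: 9 5-(benzyloxy)-2-[4-(benzyloxy)phenyl]-8-iodo-7-(methoxymethoxy)-4H-chromen-4-one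
Product: 10 5-(benzyloxy)-2-[4-(benzyloxy)phenyl]-7-hydroxy-8-iodo-4H-chromen-4-one
Conditions: 3 M HCl, MeOH/THF (1:1), 50 °C
Reagents that add atoms: none
Why: Acid-catalysed acetal exchange removes the methoxymethyl group as dimethoxymethane; benzyl ethers are stable, and the protonated flavone is too electron-poor for protodeiodination.

Step 7
Reactants: 10 5-(benzyloxy)-2-[4-(benzyloxy)phenyl]-7-hydroxy-8-iodo-4H-chromen-4-one
Product: 11 5-(benzyloxy)-2-[4-(benzyloxy)phenyl]-8-iodo-7-[(triisopropylsilyl)oxy]-4H-chromen-4-one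
Conditions: TIPSCl (1.5 equiv), imidazole (3 equiv), DMAP (cat.), DMF, 40 °C
Reagents that add atoms: triisopropylsilyl chloride, CC(C)[Si](Cl)(C(C)C)C(C)C
Why: Silylation of the acidic 7-hydroxyl; the bulky silyl ether should survive the coupling and the acidic key step, can be removed without base, and leaves O7 hindered and weakly nucleophilic next to the alkyne.

Step 8
Reactants: 11 5-(benzyloxy)-2-[4-(benzyloxy)phenyl]-8-iodo-7-[(triisopropylsilyl)oxy]-4H-chromen-4-one; 12 N-ethynyl-N,4-dimethylbenzenesulfonamide
Product: 13 N-({5-(benzyloxy)-2-[4-(benzyloxy)phenyl]-4-oxo-7-[(triisopropylsilyl)oxy]-4H-chromen-8-yl}ethynyl)-N,4-dimethylbenzenesulfonamide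
Conditions: Pd(PPh3)4 (5 mol %), CuI (5 mol %), Et3N, THF, 50 °C, argon; 12 (1.5 equiv) added slowly
Reagents that add atoms: none
Why: Sonogashira coupling of a terminal N-sulfonyl ynamide with an aryl iodide (oxidative addition to zerovalent palladium, copper acetylide transmetalation, reductive elimination). Slow addition under argon should curb oxidative dimerisation of 12, and the tertiary amine does not add to the ynamide.

Step 9
Reactants: 13 N-({5-(benzyloxy)-2-[4-(benzyloxy)phenyl]-4-oxo-7-[(triisopropylsilyl)oxy]-4H-chromen-8-yl}ethynyl)-N,4-dimethylbenzenesulfonamide; 5 1,3-bis(benzyloxy)-5-{[4-(benzyloxy)phenyl](methoxy)methoxy}benzene (racemic)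
Product: 16 (2S)-N-{5,7-bis(benzyloxy)-2-[4-(benzyloxy)phenyl]-3-{5-(benzyloxy)-2-[4-(benzyloxy)phenyl]-4-oxo-7-[(triisopropylsilyl)oxy]-4H-chromen-8-yl}-2H-chromen-4-yl}-N,4-dimethylbenzenesulfonamide, via aryl oxocarbenium ion 14 (not isolated), via keteniminium ion 15 (not isolated)
Conditions: chiral imidodiphosphorimidate (IDPi) Brønsted acid (3,3'-diaryl-BINOL-derived, N-triflyl; 10 mol %), 5 Å MS, CHCl3/toluene, −40 °C; 5 (1.5 equiv) added over 6 h
Reagents that add atoms: none
Why: Proposed new method: the chiral acid protonates the methoxy oxygen of 5 and methanol leaves into the sieves, giving the O-aryl oxocarbenium ion 14 as a contact ion pair with the chiral anion, on which both enantiomers of 5 converge. The nucleophilic β-carbon of ynamide 13 (the carbon bearing the flavone) adds to the oxocarbenium carbon on the face left open by the anion, which forms C2–C3, sets C2 and generates keteniminium ion 15. The sp carbon of 15 is then attacked, in the plane of its C=N bond, by one of the two equivalent ortho carbons of the 3,5-bis(benzyloxy)phenoxy ring (intramolecular Friedel–Crafts alkenylation, 6-exo-dig with respect to the C=N bond), which forms C4–C4a and closes ring C; loss of the ring proton returns the acid. The closest known reactions are the Lewis-acid-mediated oxa-Povarov reaction of aryl oxocarbenium ions with alkenes and keteniminium-terminated Povarov reactions of ynamides with N-aryl iminium ions; control of an acyclic O-aryl oxocarbenium ion by a chiral counter-anion is without precedent, although confined acids of this class do control additions to other oxocarbenium ions. Regiochemistry follows from the polarisation of the ynamide by nitrogen and from the symmetry of ring A, and C2 is controlled by the catalyst alone, so the antipode that leads to (2S)-16 has to be found in a first screen; any isomerism about the C3–C8'' axis of 16 is of no consequence because it converges in step 10. The step needs ionisation by loss of methanol and not of the phenol, and ring closure faster than capture of 15 by O7 or by methanol; the exposed and more basic methoxy oxygen, the low temperature, the sieves, slow addition of 5 and the hindered silyl ether are meant to secure this, and the substituent on C3 twists the flavone out of the plane in which O7 would have to attack. The bond to the hindered C8'' already exists, so the congested junction is never made by a bimolecular attack at that carbon.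

Step 10
Reactants: 16 (2S)-N-{5,7-bis(benzyloxy)-2-[4-(benzyloxy)phenyl]-3-{5-(benzyloxy)-2-[4-(benzyloxy)phenyl]-4-oxo-7-[(triisopropylsilyl)oxy]-4H-chromen-8-yl}-2H-chromen-4-yl}-N,4-dimethylbenzenesulfonamide
Product: 17 (2R,3S)-5,7-bis(benzyloxy)-2-[4-(benzyloxy)phenyl]-3-{5-(benzyloxy)-2-[4-(benzyloxy)phenyl]-4-oxo-7-[(triisopropylsilyl)oxy]-4H-chromen-8-yl}-2,3-dihydro-4H-chromen-4-one
Conditions: 2 M aq. HCl/THF (1:4), 45 °C
Reagents that add atoms: water, O
Why: Enamide hydrolysis: protonation at C3 gives a C4 cation stabilised by nitrogen, by O1 and by the 5,7-dialkoxy ring, water adds and the sulfonamide leaves. C3 then equilibrates through the enol under the same acid to the 2,3-trans ketone with both large groups equatorial, while C2 is not touched; any loss of the silyl group converges on 18.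

Step 11
Reactants: 17 (2R,3S)-5,7-bis(benzyloxy)-2-[4-(benzyloxy)phenyl]-3-{5-(benzyloxy)-2-[4-(benzyloxy)phenyl]-4-oxo-7-[(triisopropylsilyl)oxy]-4H-chromen-8-yl}-2,3-dihydro-4H-chromen-4-one
Product: 18 (2R,3S)-5,7-bis(benzyloxy)-2-[4-(benzyloxy)phenyl]-3-{5-(benzyloxy)-2-[4-(benzyloxy)phenyl]-7-hydroxy-4-oxo-4H-chromen-8-yl}-2,3-dihydro-4H-chromen-4-one
Conditions: HF·pyridine, pyridine, THF, 0 °C to rt (PTFE vessel)
Reagents that add atoms: none
Why: Fluoride-induced cleavage of the aryl silyl ether in a buffered, weakly acidic medium; a basic fluoride source is avoided because base would open ring C and endanger C2.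

Step 12
Reactants: 18 (2R,3S)-5,7-bis(benzyloxy)-2-[4-(benzyloxy)phenyl]-3-{5-(benzyloxy)-2-[4-(benzyloxy)phenyl]-7-hydroxy-4-oxo-4H-chromen-8-yl}-2,3-dihydro-4H-chromen-4-one
Product: 20 sodium 5-(benzyloxy)-2-[4-(benzyloxy)phenyl]-8-{(2R,3S)-5,7-bis(benzyloxy)-2-[4-(benzyloxy)phenyl]-4-oxo-3,4-dihydro-2H-chromen-3-yl}-4-oxo-4H-chromen-7-yl sulfate, via pyridinium aryl sulfate 19 (not isolated)
Conditions: SO3·pyridine (6 equiv), pyridine, 40 °C; then cold sat. aq. NaHCO3; C18 or Sephadex LH-20
Reagents that add atoms: sulfur trioxide–pyridine complex, O=S(=O)=O.c1ccncc1; sodium hydrogen carbonate, [Na+].OC([O-])=O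
Why: O-Sulfation of the only free phenol by an amine–SO3 complex, then cation exchange to the sodium salt; the site is fixed by the protecting-group pattern, and pyridine is too weak a base to open ring C under these conditions.

Step 13
Reactants: 20 sodium 5-(benzyloxy)-2-[4-(benzyloxy)phenyl]-8-{(2R,3S)-5,7-bis(benzyloxy)-2-[4-(benzyloxy)phenyl]-4-oxo-3,4-dihydro-2H-chromen-3-yl}-4-oxo-4H-chromen-7-yl sulfate
Product: 22 5-hydroxy-2-(4-hydroxyphenyl)-8-[(2R,3S)-5,7-dihydroxy-2-(4-hydroxyphenyl)-4-oxo-3,4-dihydro-2H-chromen-3-yl]-4-oxo-4H-chromen-7-yl hydrogen sulfate, via target sodium salt 21 (not isolated)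
Conditions: H2 (1 atm), 10% Pd/C, THF/MeOH (1:1), rt, followed closely; filter; then HCl (1.0 equiv, 0.1 M), 0 °C; C18 desalting, lyophilisation
Reagents that add atoms: none
Why: Hydrogenolysis of the five aryl benzyl ethers over Pd/C, to which aryl sulfate salts are inert; the neutral medium leaves C2 and C3 alone, and a short reaction at 1 atm should spare the flavone double bond and the C4 carbonyl. One equivalent of acid in the cold converts salt 21 into the hydrogen sulfate 22.

## Compound list

1 | 4-(benzyloxy)benzaldehyde | O=Cc1ccc(OCc2ccccc2)cc1 | starting material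
2 | 1-(benzyloxy)-4-(dimethoxymethyl)benzene | COC(OC)c1ccc(OCc2ccccc2)cc1 | intermediate
3 | 3,5-bis(benzyloxy)phenol | Oc1cc(OCc2ccccc2)cc(OCc2ccccc2)c1 | starting material
4 | 1-(benzyloxy)-4-[chloro(methoxy)methyl]benzene (racemic) | COC(Cl)c1ccc(OCc2ccccc2)cc1 | intermediate (not isolated)
5 | 1,3-bis(benzyloxy)-5-{[4-(benzyloxy)phenyl](methoxy)methoxy}benzene (racemic) | COC(Oc1cc(OCc2ccccc2)cc(OCc2ccccc2)c1)c1ccc(OCc2ccccc2)cc1 | intermediate
6 | apigenin | O=c1cc(-c2ccc(O)cc2)oc2cc(O)cc(O)c12 | starting material
7 | 5-hydroxy-2-(4-hydroxyphenyl)-7-(methoxymethoxy)-4H-chromen-4-one | COCOc1cc(O)c2c(=O)cc(-c3ccc(O)cc3)oc2c1 | intermediate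
8 | 5-(benzyloxy)-2-[4-(benzyloxy)phenyl]-7-(methoxymethoxy)-4H-chromen-4-one | COCOc1cc(OCc2ccccc2)c2c(=O)cc(-c3ccc(OCc4ccccc4)cc3)oc2c1 | intermediate
9 | 5-(benzyloxy)-2-[4-(benzyloxy)phenyl]-8-iodo-7-(methoxymethoxy)-4H-chromen-4-one | COCOc1cc(OCc2ccccc2)c2c(=O)cc(-c3ccc(OCc4ccccc4)cc3)oc2c1I | intermediate
10 | 5-(benzyloxy)-2-[4-(benzyloxy)phenyl]-7-hydroxy-8-iodo-4H-chromen-4-one | Oc1cc(OCc2ccccc2)c2c(=O)cc(-c3ccc(OCc4ccccc4)cc3)oc2c1I | intermediate
11 | 5-(benzyloxy)-2-[4-(benzyloxy)phenyl]-8-iodo-7-[(triisopropylsilyl)oxy]-4H-chromen-4-one | CC(C)[Si](Oc1cc(OCc2ccccc2)c2c(=O)cc(-c3ccc(OCc4ccccc4)cc3)oc2c1I)(C(C)C)C(C)C | intermediate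
12 | N-ethynyl-N,4-dimethylbenzenesulfonamide | C#CN(C)S(=O)(=O)c1ccc(C)cc1 | starting material
13 | N-({5-(benzyloxy)-2-[4-(benzyloxy)phenyl]-4-oxo-7-[(triisopropylsilyl)oxy]-4H-chromen-8-yl}ethynyl)-N,4-dimethylbenzenesulfonamide | CN(C#Cc1c(O[Si](C(C)C)(C(C)C)C(C)C)cc(OCc3ccccc3)c2c(=O)cc(-c3ccc(OCc4ccccc4)cc3)oc12)S(=O)(=O)c1ccc(C)cc1 | intermediate
14 | {[4-(benzyloxy)phenyl]methylidene}[3,5-bis(benzyloxy)phenyl]oxonium (ion pair with the catalyst anion) | C(=[O+]c1cc(OCc2ccccc2)cc(OCc2ccccc2)c1)c1ccc(OCc2ccccc2)cc1 | intermediate (not isolated)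
15 | N-methyl-N-tosyl keteniminium ion from addition of 13 to 14, configured at the aryloxy carbon as C2 of 16 (ion pair with the catalyst anion) | C[N+](=C=C([C@@H](Oc1cc(OCc2ccccc2)cc(OCc2ccccc2)c1)c1ccc(OCc2ccccc2)cc1)c1c(O[Si](C(C)C)(C(C)C)C(C)C)cc(OCc2ccccc2)c2c(=O)cc(-c3ccc(OCc4ccccc4)cc3)oc12)S(=O)(=O)c1ccc(C)cc1 | intermediate (not isolated)
16 | (2S)-N-{5,7-bis(benzyloxy)-2-[4-(benzyloxy)phenyl]-3-{5-(benzyloxy)-2-[4-(benzyloxy)phenyl]-4-oxo-7-[(triisopropylsilyl)oxy]-4H-chromen-8-yl}-2H-chromen-4-yl}-N,4-dimethylbenzenesulfonamide | CN(C1c2c(OCc3ccccc3)cc(OCc3ccccc3)cc2O[C@@H](c2ccc(OCc3ccccc3)cc2)C=1c1c(O[Si](C(C)C)(C(C)C)C(C)C)cc(OCc3ccccc3)c2c(=O)cc(-c3ccc(OCc4ccccc4)cc3)oc12)S(=O)(=O)c1ccc(C)cc1 | intermediate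
17 | (2R,3S)-5,7-bis(benzyloxy)-2-[4-(benzyloxy)phenyl]-3-{5-(benzyloxy)-2-[4-(benzyloxy)phenyl]-4-oxo-7-[(triisopropylsilyl)oxy]-4H-chromen-8-yl}-2,3-dihydro-4H-chromen-4-one | O=C1c2c(OCc3ccccc3)cc(OCc3ccccc3)cc2O[C@@H](c2ccc(OCc3ccccc3)cc2)[C@@H]1c1c(O[Si](C(C)C)(C(C)C)C(C)C)cc(OCc3ccccc3)c2c(=O)cc(-c3ccc(OCc4ccccc4)cc3)oc12 | intermediate
18 | (2R,3S)-5,7-bis(benzyloxy)-2-[4-(benzyloxy)phenyl]-3-{5-(benzyloxy)-2-[4-(benzyloxy)phenyl]-7-hydroxy-4-oxo-4H-chromen-8-yl}-2,3-dihydro-4H-chromen-4-one | O=C1c2c(OCc3ccccc3)cc(OCc3ccccc3)cc2O[C@@H](c2ccc(OCc3ccccc3)cc2)[C@@H]1c1c(O)cc(OCc3ccccc3)c2c(=O)cc(-c3ccc(OCc4ccccc4)cc3)oc12 | intermediate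
19 | pyridinium salt of the 7''-O-sulfate of 18 | O=C1c2c(OCc3ccccc3)cc(OCc3ccccc3)cc2O[C@@H](c2ccc(OCc3ccccc3)cc2)[C@@H]1c1c(OS(=O)(=O)[O-])cc(OCc3ccccc3)c2c(=O)cc(-c3ccc(OCc4ccccc4)cc3)oc12.c1cc[nH+]cc1 | intermediate (not isolated)
20 | sodium 5-(benzyloxy)-2-[4-(benzyloxy)phenyl]-8-{(2R,3S)-5,7-bis(benzyloxy)-2-[4-(benzyloxy)phenyl]-4-oxo-3,4-dihydro-2H-chromen-3-yl}-4-oxo-4H-chromen-7-yl sulfate | O=C1c2c(OCc3ccccc3)cc(OCc3ccccc3)cc2O[C@@H](c2ccc(OCc3ccccc3)cc2)[C@@H]1c1c(OS(=O)(=O)[O-])cc(OCc3ccccc3)c2c(=O)cc(-c3ccc(OCc4ccccc4)cc3)oc12.[Na+] | intermediate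
21 | sodium 5-hydroxy-2-(4-hydroxyphenyl)-8-[(2R,3S)-5,7-dihydroxy-2-(4-hydroxyphenyl)-4-oxo-3,4-dihydro-2H-chromen-3-yl]-4-oxo-4H-chromen-7-yl sulfate | O=C1c2c(O)cc(O)cc2O[C@@H](c2ccc(O)cc2)[C@@H]1c1c(OS(=O)(=O)[O-])cc(O)c2c(=O)cc(-c3ccc(O)cc3)oc12.[Na+] | intermediate (not isolated)
22 | 5-hydroxy-2-(4-hydroxyphenyl)-8-[(2R,3S)-5,7-dihydroxy-2-(4-hydroxyphenyl)-4-oxo-3,4-dihydro-2H-chromen-3-yl]-4-oxo-4H-chromen-7-yl hydrogen sulfate | O=C1c2c(O)cc(O)cc2O[C@@H](c2ccc(O)cc2)[C@@H]1c1c(OS(=O)(=O)O)cc(O)c2c(=O)cc(-c3ccc(O)cc3)oc12 | target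

## Step count and least certain steps

Total step count: 13 (eight before the key step, four after it). Longest linear sequence: 11 steps, from 6 to 22 (steps 3 to 13).

Step 9 (key step, proposed new method). What may go wrong:
- ionisation of 5 in the wrong sense (departure of the phenol instead of methanol), followed by C-alkylation of the liberated phenol;
- poor facial discrimination in the ion pair;
- capture of the keteniminium ion by O7 after silyl loss (benzofuran formation) or by methanol;
- buffering of the acid by the basic flavone carbonyl.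

Fallback by known chemistry, setting out from 9 and 1 and returning at 18. Commercial 1-[2,4-bis(benzyloxy)-6-hydroxyphenyl]ethanone would be protected (MOMCl, NaH, THF) as 1-[2,4-bis(benzyloxy)-6-(methoxymethoxy)phenyl]ethanone F1. Palladium-catalysed enolate arylation of F1 with iodide 9 (Pd2(dba)3, Xantphos, K3PO4, dioxane, 90 °C) should give the bis(methoxymethyl) deoxybenzoin F2, and HCl in MeOH/THF would free both phenols to give the dihydroxy deoxybenzoin F3. Condensation of F3 with 1 (piperidine, EtOH, reflux; Knoevenagel condensation followed by oxa-Michael closure) should give the trans flavanone as a racemate, that is 18 together with its (2S,3R) enantiomer F4. Chromatography on a chiral stationary phase would deliver 18, which re-enters at step 12.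

Step 8. What may go wrong: slow coupling at the di-ortho-substituted iodide, with oxidative dimerisation or hydration of the terminal ynamide taking over. Fallback from 11 to 13, forming the C–N bond last: Sonogashira coupling of 11 with ethynyltrimethylsilane (PdCl2(PPh3)2, CuI, Et3N, THF, 60 °C) to the 8-[(trimethylsilyl)ethynyl]flavone F5; desilylative bromination (NBS, AgNO3 cat., acetone, rt) to the 8-(bromoethynyl)flavone F6; copper-catalysed amidation of F6 with N-methyl-p-toluenesulfonamide (CuSO4·5H2O, 1,10-phenanthroline, K3PO4, toluene, 70 °C) to 13.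

Step 10. What may go wrong: C3 protonation of the tetrasubstituted N-sulfonyl enamide may be so slow that the acid strength needed starts to ionise the doubly benzylic C2–O1 bond (erosion of enantiopurity) or to cleave benzyl ethers. Fallback from 11 to 17 with a more easily hydrolysed enamide: the bromoalkyne F6 (made from 11 through F5 as above) would be coupled with 1,3-oxazolidin-2-one under the same copper conditions to the N-acyl ynamide F7. The annulation of step 9 with 5 would give the 4-(2-oxo-1,3-oxazolidin-3-yl)-2H-chromene F8, whose ene-carbamate should hydrolyse with dilute aqueous oxalic acid in THF at room temperature to 17.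

Step 5. What may go wrong: attack of the iodinating agent at C6 or at C3, or loss of the acetal at O7 followed by over-iodination. Fallback from 8 to 10 with the free phenol as directing group: acid methanolysis of 8 (HCl, MeOH/THF) to 5-(benzyloxy)-2-[4-(benzyloxy)phenyl]-7-hydroxy-4H-chromen-4-one F9, then ortho-iodination of the phenol under basic conditions (I2, morpholine, CH2Cl2, 0 °C), which should favour C8 between the hydroxyl and the ring oxygen, to give 10.

Step 13. What may go wrong: partial saturation of the flavone C2''=C3'' bond or reduction at C4 during the fivefold hydrogenolysis, and solvolysis of the sulfate once the free acid is formed. Fallback from 17 to 21 without a reductive step: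
- debenzylation with BCl3 and pentamethylbenzene (CH2Cl2, −78 °C) to the silylated pentaphenol F10;
- acetylation (Ac2O, pyridine, DMAP) to the pentaacetate F11;
- desilylation (HF·pyridine) to the pentaacetate with free 7''-hydroxyl F12;
- sulfation as in step 12 to the sodium sulfate pentaacetate F13;
- neutral deacetylation (NH4OAc, MeOH/H2O, rt) to 21, which is protonated as in step 13.

## Further compounds

F1 | step 9 | 1-[2,4-bis(benzyloxy)-6-(methoxymethoxy)phenyl]ethanone | CC(=O)c1c(OCOC)cc(OCc2ccccc2)cc1OCc1ccccc1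
F2 | step 9 | 1-[2,4-bis(benzyloxy)-6-(methoxymethoxy)phenyl]-2-{5-(benzyloxy)-2-[4-(benzyloxy)phenyl]-7-(methoxymethoxy)-4-oxo-4H-chromen-8-yl}ethanone | COCOc1cc(OCc2ccccc2)cc(OCc2ccccc2)c1C(=O)Cc1c(OCOC)cc(OCc2ccccc2)c2c(=O)cc(-c3ccc(OCc4ccccc4)cc3)oc12
F3 | step 9 | 1-[2,4-bis(benzyloxy)-6-hydroxyphenyl]-2-{5-(benzyloxy)-2-[4-(benzyloxy)phenyl]-7-hydroxy-4-oxo-4H-chromen-8-yl}ethanone | Oc1cc(OCc2ccccc2)cc(OCc2ccccc2)c1C(=O)Cc1c(O)cc(OCc2ccccc2)c2c(=O)cc(-c3ccc(OCc4ccccc4)cc3)oc12
F4 | step 9 | (2S,3R) enantiomer of 18, formed with 18 as the racemate | O=C1c2c(OCc3ccccc3)cc(OCc3ccccc3)cc2O[C@H](c2ccc(OCc3ccccc3)cc2)[C@H]1c1c(O)cc(OCc3ccccc3)c2c(=O)cc(-c3ccc(OCc4ccccc4)cc3)oc12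
F5 | step 8 | 5-(benzyloxy)-2-[4-(benzyloxy)phenyl]-7-[(triisopropylsilyl)oxy]-8-[(trimethylsilyl)ethynyl]-4H-chromen-4-one | C[Si](C)(C)C#Cc1c(O[Si](C(C)C)(C(C)C)C(C)C)cc(OCc2ccccc2)c2c(=O)cc(-c3ccc(OCc4ccccc4)cc3)oc12
F6 | step 8 | 5-(benzyloxy)-2-[4-(benzyloxy)phenyl]-8-(bromoethynyl)-7-[(triisopropylsilyl)oxy]-4H-chromen-4-one | BrC#Cc1c(O[Si](C(C)C)(C(C)C)C(C)C)cc(OCc2ccccc2)c2c(=O)cc(-c3ccc(OCc4ccccc4)cc3)oc12
F7 | step 10 | 3-({5-(benzyloxy)-2-[4-(benzyloxy)phenyl]-4-oxo-7-[(triisopropylsilyl)oxy]-4H-chromen-8-yl}ethynyl)-1,3-oxazolidin-2-one | O=C1OCCN1C#Cc1c(O[Si](C(C)C)(C(C)C)C(C)C)cc(OCc2ccccc2)c2c(=O)cc(-c3ccc(OCc4ccccc4)cc3)oc12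
F8 | step 10 | 3-{(2S)-5,7-bis(benzyloxy)-2-[4-(benzyloxy)phenyl]-3-{5-(benzyloxy)-2-[4-(benzyloxy)phenyl]-4-oxo-7-[(triisopropylsilyl)oxy]-4H-chromen-8-yl}-2H-chromen-4-yl}-1,3-oxazolidin-2-one | O=C1OCCN1C1c2c(OCc3ccccc3)cc(OCc3ccccc3)cc2O[C@@H](c2ccc(OCc3ccccc3)cc2)C=1c1c(O[Si](C(C)C)(C(C)C)C(C)C)cc(OCc3ccccc3)c2c(=O)cc(-c3ccc(OCc4ccccc4)cc3)oc12
F9 | step 5 | 5-(benzyloxy)-2-[4-(benzyloxy)phenyl]-7-hydroxy-4H-chromen-4-one | Oc1cc(OCc2ccccc2)c2c(=O)cc(-c3ccc(OCc4ccccc4)cc3)oc2c1
F10 | step 13 | (2R,3S)-5,7-dihydroxy-2-(4-hydroxyphenyl)-3-{5-hydroxy-2-(4-hydroxyphenyl)-4-oxo-7-[(triisopropylsilyl)oxy]-4H-chromen-8-yl}-2,3-dihydro-4H-chromen-4-one | O=C1c2c(O)cc(O)cc2O[C@@H](c2ccc(O)cc2)[C@@H]1c1c(O[Si](C(C)C)(C(C)C)C(C)C)cc(O)c2c(=O)cc(-c3ccc(O)cc3)oc12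
F11 | step 13 | pentaacetate of F10 | O=C1c2c(OC(C)=O)cc(OC(C)=O)cc2O[C@@H](c2ccc(OC(C)=O)cc2)[C@@H]1c1c(O[Si](C(C)C)(C(C)C)C(C)C)cc(OC(C)=O)c2c(=O)cc(-c3ccc(OC(C)=O)cc3)oc12
F12 | step 13 | pentaacetate with free flavone 7''-hydroxyl | O=C1c2c(OC(C)=O)cc(OC(C)=O)cc2O[C@@H](c2ccc(OC(C)=O)cc2)[C@@H]1c1c(O)cc(OC(C)=O)c2c(=O)cc(-c3ccc(OC(C)=O)cc3)oc12
F13 | step 13 | sodium 7''-sulfate of the pentaacetate F12 | O=C1c2c(OC(C)=O)cc(OC(C)=O)cc2O[C@@H](c2ccc(OC(C)=O)cc2)[C@@H]1c1c(OS(=O)(=O)[O-])cc(OC(C)=O)c2c(=O)cc(-c3ccc(OC(C)=O)cc3)oc12.[Na+]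
A1 | alternative 1 | 2-hydroxy-4,6-bis(benzyloxy)benzaldehyde | O=Cc1c(O)cc(OCc2ccccc2)cc1OCc1ccccc1
A2 | alternative 1 | 5-(benzyloxy)-2-[4-(benzyloxy)phenyl]-8-{(E)-2-[4-(benzyloxy)phenyl]ethenyl}-7-(methoxymethoxy)-4H-chromen-4-one | COCOc1cc(OCc2ccccc2)c2c(=O)cc(-c3ccc(OCc4ccccc4)cc3)oc2c1/C=C/c1ccc(OCc2ccccc2)cc1
A3 | alternative 1 | 2,3-trans-3,4-trans-5,7-bis(benzyloxy)-2-[4-(benzyloxy)phenyl]-4-methoxy-3-{5-(benzyloxy)-2-[4-(benzyloxy)phenyl]-7-(methoxymethoxy)-4-oxo-4H-chromen-8-yl}chromane, C2 in space as in 22 | CO[C@H]1c2c(OCc3ccccc3)cc(OCc3ccccc3)cc2O[C@@H](c2ccc(OCc3ccccc3)cc2)[C@@H]1c1c(OCOC)cc(OCc3ccccc3)c2c(=O)cc(-c3ccc(OCc4ccccc4)cc3)oc12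
A4 | alternative 2 | 2-{2-acetoxy-1-[4-(benzyloxy)phenyl]-2-{5-(benzyloxy)-2-[4-(benzyloxy)phenyl]-7-[(tert-butyldimethylsilyl)oxy]-4-oxo-4H-chromen-8-yl}ethoxy}-4,6-bis(benzyloxy)benzaldehyde, aryloxy carbon in space as C2 of 22, acetoxy carbon of either configuration | O=Cc1c(OCc2ccccc2)cc(OCc2ccccc2)cc1O[C@@H](c1ccc(OCc2ccccc2)cc1)C(OC(C)=O)c1c(O[Si](C)(C)C(C)(C)C)cc(OCc2ccccc2)c2c(=O)cc(-c3ccc(OCc4ccccc4)cc3)oc12
A5 | alternative 2 | (2R,3S)-penta-O-benzyl flavanone–flavone with free flavone 7''-hydroxyl, identical with 18 | O=C1c2c(OCc3ccccc3)cc(OCc3ccccc3)cc2O[C@@H](c2ccc(OCc3ccccc3)cc2)[C@@H]1c1c(O)cc(OCc3ccccc3)c2c(=O)cc(-c3ccc(OCc4ccccc4)cc3)oc12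
A6 | alternative 3 | 2-diazo-2-{5-(benzyloxy)-2-[4-(benzyloxy)phenyl]-4-oxo-7-[(triisopropylsilyl)oxy]-4H-chromen-8-yl}-1-{2,4,6-tris[(4-benzyloxybenzyl)oxy]phenyl}ethanone | [N-]=[N+]=C(C(=O)c1c(OCc2ccc(OCc3ccccc3)cc2)cc(OCc2ccc(OCc3ccccc3)cc2)cc1OCc1ccc(OCc2ccccc2)cc1)c1c(O[Si](C(C)C)(C(C)C)C(C)C)cc(OCc2ccccc2)c2c(=O)cc(-c3ccc(OCc4ccccc4)cc3)oc12
A7 | alternative 3 | (2R,3S)-5,7-bis[(4-benzyloxybenzyl)oxy]-2-[4-(benzyloxy)phenyl]-3-{5-(benzyloxy)-2-[4-(benzyloxy)phenyl]-4-oxo-7-[(triisopropylsilyl)oxy]-4H-chromen-8-yl}-2,3-dihydro-4H-chromen-4-one | O=C1c2c(OCc3ccc(OCc4ccccc4)cc3)cc(OCc3ccc(OCc4ccccc4)cc3)cc2O[C@@H](c2ccc(OCc3ccccc3)cc2)[C@@H]1c1c(O[Si](C(C)C)(C(C)C)C(C)C)cc(OCc3ccccc3)c2c(=O)cc(-c3ccc(OCc4ccccc4)cc3)oc12
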